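The constants of the two steps competing for substrate are 0.832 /M/s for coupling with coupling partner, which makes target, and 0.164 /M/s for self-condensation, where substrate goes two at a time.

all flasks: time 1.0 min

| charge | substrate | coupling partner | remark |
|---|---|---|---|
| epsilon | 0.20 M | 0.200 M (fed, over 40 s) | all else is in the flask from the start; the feed brings no volume worth counting |
| zeta | 0.20 M | 0.200 M | everything together at the start |
| delta | 0.20 M (fed, over 40 s) | 0.200 M | all else is in the flask from the start; the feed brings no volume worth counting |

* the best flask by amount of target, in percent of the substrate charged; "all alike" if 1.5 percentage points covers them all (epsilon / zeta / delta / all alike)
* amount of target at the end, in percent of the substrate charged, epsilon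
* amount of target at the end, in percent of the substrate charged, zeta
* amount of target at the end, in percent of the substrate charged, delta

- in percentages every species weighs as the substrate in it: one self-condensation product counts as two
- for target the crystals are counted in
- a doubled species enters its step squared and goes two at a time
- as a solid, counted per litre of solution: crystals
- run time (epsilon): 1.0 min

    2 substrate → self-condensation product (k1 = 0.164 /M/s)
    coupling partner → decomposition product (k2 = 2.59 × 10⁻⁴ /s)
    substrate + 2 coupling partner → side product (k3 = 0.0788 /M²/s)
    crystals ⇌ target, rate k4*(cs4 - [target]) while solid is left; crystals form when [target] > cs4 (cs4 = 19 mM, k4 = 1.59 /s)
    substrate + coupling partner → target (k5 = 0.832 /M/s)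

Dividing the first constant by twice the second gives 2.54, the split number. Multiplied by coupling partner over substrate at any moment, it tells how many substrate go to target for each one lost to self-condensation, a selectivity factor. Call that product the ratio; target's share of reacted substrate is then the ratio over one plus the ratio. I read it flask by flask.

In zeta the charges are equal, so the ratio starts at the split number, and it climbs as substrate goes to self-condensation as well as to coupling. Integrating that drift until substrate has reacted away, target comes to 78.5 %.

In epsilon, substrate's self-condensation half-life is 15.2 s, shorter than the feed. By then 0.0762 M of coupling partner has come. Setting that crudely against the substrate charge gives a ratio of 0.967, so target comes to 49.2 %.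

In delta at mid-feed, with coupling partner near 0.100 M, substrate coupling as it arrives sits near 0.0601 M. The ratio is 4.22, so target comes to 80.8 %, and delta leads.

One number was not enough, though. It splits what reacts, not how much has reacted. Delta's last substrate arrives 20.0 s before the end, and as coupling partner falls towards my final level of 0.0383 M, the half-life of substrate by coupling lengthens towards 21.7 s. So I expect delta below my figure.

The forecast says 45 %, 75 % and 77 % with delta best, since “keeping substrate low (delta) suppresses that second-order loss”. The simulation gives 47.1 % for epsilon, 75.7 % for zeta and 78.2 % for delta, so delta is best.

In delta, coupling had done 6.8 % of its turnover by 0.100 min, while self-condensation passed the midpoint of its own at 0.576 min. Substrate averaged 0.0324 M over the feed, and 9.53 % of it still stood at the end. Delta's target is 6.83 times its self-condensation product. In a further flask like delta but with 0.050 M of coupling partner, 0.0250 M of partner against 0.100 M of substrate fed by mid-feed gives, with the split number, a ratio of 0.634; at its end that flask holds 23.8 % of target against 47.5 % of self-condensation product, 0.501 to one.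

Its constants stand for no real mixture; the result is computed.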